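**Retrosynthetic overview**

1. Ring A is the cyclohexanone (C1 = ketone carbon, C2 = CMe2, C3 = CH carrying the side chain, C4 = C(Me)OH, C5 and C6 = CH2). The coumarin bicycle is bought as umbelliferone and joined last by Mitsunobu etherification of a primary alcohol; the side-chain carbinol centre comes from (R)-linalool and travels as a 1,3-dioxane.
2. C4–OH is traced back to C4–CHO (Baeyer–Villiger, retention). The C1 ketone with its C2 gem-dimethyl group is traced back through a siloxycyclopropane to a C1(OSi)=C2(Me) silyl enol ether.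
3. Enabling feature: in ring A the ketone carbon C1 lies 1,4 to the carbinol carbon C4, C2 is its fully substituted α-carbon, and C3/C4 are adjacent stereocentres. A C1=C2 enol ether therefore turns ring A into a cyclohexene that opens across C3–C4 and C5–C6 into the diene C6=C1(OSi)–C2(Me)=C3 and methacrolein (C4=C5).
4. The diene comes from the (E)-enone made by Wittig olefination of the linalool-derived aldehyde.
5. Order of ring formation: 1,3-dioxane (temporary), ring A by the cycloaddition, cyclopropane on ring A (temporary), coumarin attached last.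

Key step: step 6

Assumption 1: the enal face shielded by the (S)-configured catalyst in step 6 is taken from the accepted pre-transition-state model (s-trans enal, formyl C–H···O contact, diene approach anti to the shielding phenyl group); the (R)-configured catalyst would be used in the same step if the opposite sense were found.
Assumption 2: the ring-fusion configuration of the cyclopropane in compounds 12–15 is left undefined, because both of its new centres are erased in step 9.

**Route**

Step 1
Reactants: 1 (R)-(−)-linalool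
Product: 3 (3R)-3,7-dimethyloct-6-ene-1,3-diol, via B-alkyl-9-BBN adduct 2 (not isolated)
Conditions: 9-BBN (1.5 equiv), THF, 0 °C → rt; then aq. NaOH, H2O2, 0 °C → rt
Reagents that add atoms: 9-borabicyclo[3.3.1]nonane, B1C2CCCC1CCC2 (boron stays only in intermediate 2); hydrogen peroxide, OO
Why: Hydroboration with the bulky dialkylborane should take place only at the monosubstituted vinyl group, anti-Markovnikov, leaving the trisubstituted alkene alone, and oxidation of the C–B bond gives the primary alcohol without touching the carbinol centre.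

Step 2
Reactants: 3 (3R)-3,7-dimethyloct-6-ene-1,3-diol
Product: 4 (4R)-2,2,4-trimethyl-4-(4-methylpent-3-en-1-yl)-1,3-dioxane
Conditions: 2,2-dimethoxypropane, PPTS (cat.), CH2Cl2, rt
Reagents that add atoms: 2,2-dimethoxypropane, COC(C)(C)OC
Why: Acid-catalysed transacetalisation closes the six-membered isopropylidene acetal of the 1,3-diol, which masks the primary and the tertiary hydroxyl in one step.

Step 3
Reactants: 4 (4R)-2,2,4-trimethyl-4-(4-methylpent-3-en-1-yl)-1,3-dioxane
Product: 6 3-[(4R)-2,2,4-trimethyl-1,3-dioxan-4-yl]propanal, via secondary ozonide 5 (not isolated)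
Conditions: O3, CH2Cl2, −78 °C; then PPh3, −78 °C → rt
Reagents that add atoms: ozone, [O-][O+]=O
Why: Ozonolysis of the only alkene with reductive work-up should give the aldehyde and acetone, the acetal being inert.

Step 4
Reactants: 6 3-[(4R)-2,2,4-trimethyl-1,3-dioxan-4-yl]propanal; 7 3-(triphenylphosphoranylidene)butan-2-one
Product: 8 (3E)-3-methyl-6-[(4R)-2,2,4-trimethyl-1,3-dioxan-4-yl]hex-3-en-2-one
Conditions: toluene, 90 °C
Reagents that add atoms: none
Why: Wittig olefination with a stabilised α-branched acyl ylide should give the trisubstituted enone with E geometry (acyl group trans to the chain).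

Step 5
Reactants: 8 (3E)-3-methyl-6-[(4R)-2,2,4-trimethyl-1,3-dioxan-4-yl]hex-3-en-2-one
Product: 9 triisopropyl({(3E)-3-methyl-6-[(4R)-2,2,4-trimethyl-1,3-dioxan-4-yl]hexa-1,3-dien-2-yl}oxy)silane
Conditions: TIPSOTf, Et3N, CH2Cl2, −78 → 0 °C
Reagents that add atoms: triisopropylsilyl trifluoromethanesulfonate, CC(C)[Si](C(C)C)(C(C)C)OS(=O)(=O)C(F)(F)F
Why: Soft enolisation of the methyl ketone (silyl triflate and amine) removes a proton from the α'-methyl group under kinetic control and should give the cross-conjugated 2-silyloxy-1,3-diene with the E geometry of the trisubstituted alkene unchanged.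

Step 6
Reactants: 9 triisopropyl({(3E)-3-methyl-6-[(4R)-2,2,4-trimethyl-1,3-dioxan-4-yl]hexa-1,3-dien-2-yl}oxy)silane; 10 methacrolein
Product: 11 (1S,2R)-1,3-dimethyl-2-{2-[(4R)-2,2,4-trimethyl-1,3-dioxan-4-yl]ethyl}-4-[(triisopropylsilyl)oxy]cyclohex-3-ene-1-carbaldehyde
Conditions: (S)-tetrahydro-1-(2-methylphenyl)-3,3-diphenyl-1H,3H-pyrrolo[1,2-c][1,3,2]oxazaborole (20 mol %), (CF3SO2)2NH (18 mol %), CH2Cl2, −78 → −40 °C
Reagents that add atoms: none
Why: Methacrolein bound s-trans to the cationic boron Lewis acid is attacked by the silyloxy diene in a concerted but asynchronous [4+2] cycloaddition, in which the bond from the unsubstituted CH2 terminus of the enol ether to the enal β-carbon (C6–C5 of ring A) leads and the bond from the alkyl-bearing diene terminus to the enal α-carbon (C3–C4) follows. The closest known reaction type is the oxazaborolidinium-catalysed enantioselective Diels–Alder reaction of 2-(trialkylsilyloxy)-1,3-dienes with 2-substituted acroleins. Ring A is closed as a cyclohexene by suprafacial–suprafacial [4+2] cycloaddition, both sigma bonds being made in the same event without a separate ionic ring closure. The quaternary carbon C4 is set by the catalyst, whose phenyl group shields one face of the bound enal so that the diene should add to the re face of the α-carbon (S at the formyl-bearing carbon), and C3 follows from the E geometry of the diene together with the endo orientation of the formyl group, which places CHO cis to the side chain (R at the neighbouring CH). The step needs regioselectivity (secured by the 2-silyloxy donor, which makes the CH2 terminus the nucleophilic end, and reinforced by the alkyl group on the other terminus), endo selectivity (secured by the Lewis-acid-bound formyl group and the absence of inside substituents on the acyclic diene) and enantiofacial selectivity (catalyst control, the dioxane centre being too remote to interfere). The regiodefined C1=C2 silyl enol ether left in the adduct is what later delivers the second C2 methyl group and the C1 ketone.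

Step 7
Reactants: 11 (1S,2R)-1,3-dimethyl-2-{2-[(4R)-2,2,4-trimethyl-1,3-dioxan-4-yl]ethyl}-4-[(triisopropylsilyl)oxy]cyclohex-3-ene-1-carbaldehyde
Product: 12 (2R,3S)-1,3-dimethyl-2-{2-[(4R)-2,2,4-trimethyl-1,3-dioxan-4-yl]ethyl}-6-[(triisopropylsilyl)oxy]bicyclo[4.1.0]heptane-3-carbaldehyde
Conditions: Et2Zn (3 equiv), CH2I2 (6 equiv), CH2Cl2, 0 °C → rt
Reagents that add atoms: diiodomethane, ICI
Why: Simmons–Smith cyclopropanation by the electrophilic zinc carbenoid should occur at the electron-rich enol ether double bond while aldehyde and acetal stay untouched; the new CH2 is the latent second methyl group, the enol ether is thereby protected from peracid, and the two new cyclopropane centres are of no consequence.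

Step 8
Reactants: 12 (2R,3S)-1,3-dimethyl-2-{2-[(4R)-2,2,4-trimethyl-1,3-dioxan-4-yl]ethyl}-6-[(triisopropylsilyl)oxy]bicyclo[4.1.0]heptane-3-carbaldehyde
Product: 14 (2R,3S)-1,3-dimethyl-2-{2-[(4R)-2,2,4-trimethyl-1,3-dioxan-4-yl]ethyl}-6-[(triisopropylsilyl)oxy]bicyclo[4.1.0]heptan-3-ol, via tertiary formate 13 (not isolated)
Conditions: mCPBA, NaHCO3 (buffer), CH2Cl2, 0 °C → rt; then K2CO3, MeOH, rt
Reagents that add atoms: 3-chloroperoxybenzoic acid, OOC(=O)c1cccc(Cl)c1
Why: In the Baeyer–Villiger oxidation of the α-quaternary aldehyde the tertiary alkyl group should migrate with retention of configuration to give the formate, so the C–O bond takes the place of the C–CHO bond set in step 6, and methanolysis frees the tertiary alcohol.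

Step 9
Reactants: 14 (2R,3S)-1,3-dimethyl-2-{2-[(4R)-2,2,4-trimethyl-1,3-dioxan-4-yl]ethyl}-6-[(triisopropylsilyl)oxy]bicyclo[4.1.0]heptan-3-ol
Product: 16 (3R,4S)-4-hydroxy-2,2,4-trimethyl-3-{2-[(4R)-2,2,4-trimethyl-1,3-dioxan-4-yl]ethyl}cyclohexan-1-one, via cyclopropanol 15 (not isolated)
Conditions: Bu4NF, THF, rt; then KOH, MeOH–H2O, 40 °C
Reagents that add atoms: none
Why: Fluoride desilylation followed by base-induced ring opening of the cyclopropanol (homoenolate protonation) should cleave the bond to the unsubstituted CH2, the less substituted carbanion being the better leaving carbon, which gives the ketone with the second methyl group on the α-carbon.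

Step 10
Reactants: 16 (3R,4S)-4-hydroxy-2,2,4-trimethyl-3-{2-[(4R)-2,2,4-trimethyl-1,3-dioxan-4-yl]ethyl}cyclohexan-1-one
Product: 17 (3R,4S)-3-[(3R)-3,5-dihydroxy-3-methylpentyl]-4-hydroxy-2,2,4-trimethylcyclohexan-1-one
Conditions: AcOH–THF–H2O (3:1:1), 40 °C
Reagents that add atoms: none
Why: Mild aqueous acid hydrolysis of the isopropylidene acetal should free the primary and tertiary hydroxyls without dehydrating the tertiary alcohols.

Step 11
Reactants: 17 (3R,4S)-3-[(3R)-3,5-dihydroxy-3-methylpentyl]-4-hydroxy-2,2,4-trimethylcyclohexan-1-one; 18 umbelliferone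
Product: 19 7-({(3R)-3-hydroxy-5-[(1R,2S)-2-hydroxy-2,6,6-trimethyl-5-oxocyclohexyl]-3-methylpentyl}oxy)-2H-chromen-2-one
Conditions: PPh3, DIAD, THF, 0 °C → rt
Reagents that add atoms: none
Why: In the Mitsunobu etherification only the primary alcohol is activated as its alkoxyphosphonium ion and is displaced by the acidic phenol, while the two tertiary alcohols and the ketone should not react.

**Compound list**

1 | (R)-(−)-linalool, (3R)-3,7-dimethylocta-1,6-dien-3-ol | CC(C)=CCC[C@@](C)(O)C=C | starting material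
2 | 9-[(3S)-3-hydroxy-3,7-dimethyloct-6-en-1-yl]-9-borabicyclo[3.3.1]nonane (same spatial arrangement as 1; the descriptor changes by priority only) | CC(C)=CCC[C@@](C)(O)CCB1C2CCCC1CCC2 | intermediate
3 | (3R)-3,7-dimethyloct-6-ene-1,3-diol | CC(C)=CCC[C@@](C)(O)CCO | intermediate
4 | (4R)-2,2,4-trimethyl-4-(4-methylpent-3-en-1-yl)-1,3-dioxane | CC(C)=CCC[C@@](C)(O1)CCOC1(C)C | intermediate
5 | 3,3-dimethyl-5-{2-[(4R)-2,2,4-trimethyl-1,3-dioxan-4-yl]ethyl}-1,2,4-trioxolane (secondary ozonide, trioxolane CH centre undefined) | CC1(C)OOC(CC[C@@](C)(O2)CCOC2(C)C)O1 | intermediate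
6 | 3-[(4R)-2,2,4-trimethyl-1,3-dioxan-4-yl]propanal | O=CCC[C@@](C)(O1)CCOC1(C)C | intermediate
7 | 3-(triphenylphosphoranylidene)butan-2-one | CC(=O)C(C)=P(c1ccccc1)(c1ccccc1)c1ccccc1 | starting material
8 | (3E)-3-methyl-6-[(4R)-2,2,4-trimethyl-1,3-dioxan-4-yl]hex-3-en-2-one | CC(=O)/C(C)=C/CC[C@@](C)(O1)CCOC1(C)C | intermediate
9 | triisopropyl({(3E)-3-methyl-6-[(4R)-2,2,4-trimethyl-1,3-dioxan-4-yl]hexa-1,3-dien-2-yl}oxy)silane | C=C(O[Si](C(C)C)(C(C)C)C(C)C)/C(C)=C/CC[C@@](C)(O1)CCOC1(C)C | intermediate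
10 | methacrolein, 2-methylprop-2-enal | CC(=C)C=O | starting material
11 | (1S,2R)-1,3-dimethyl-2-{2-[(4R)-2,2,4-trimethyl-1,3-dioxan-4-yl]ethyl}-4-[(triisopropylsilyl)oxy]cyclohex-3-ene-1-carbaldehyde (CHO cis to the side chain) | CC1=C(O[Si](C(C)C)(C(C)C)C(C)C)CC[C@](C)(C=O)[C@@H]1CC[C@@](C)(O2)CCOC2(C)C | intermediate
12 | (2R,3S)-1,3-dimethyl-2-{2-[(4R)-2,2,4-trimethyl-1,3-dioxan-4-yl]ethyl}-6-[(triisopropylsilyl)oxy]bicyclo[4.1.0]heptane-3-carbaldehyde (cyclopropane face undefined) | CC12CC1(O[Si](C(C)C)(C(C)C)C(C)C)CC[C@](C)(C=O)[C@@H]2CC[C@@](C)(O3)CCOC3(C)C | intermediate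
13 | (2R,3S)-1,3-dimethyl-2-{2-[(4R)-2,2,4-trimethyl-1,3-dioxan-4-yl]ethyl}-6-[(triisopropylsilyl)oxy]bicyclo[4.1.0]heptan-3-yl formate | CC12CC1(O[Si](C(C)C)(C(C)C)C(C)C)CC[C@](C)(OC=O)[C@@H]2CC[C@@](C)(O3)CCOC3(C)C | intermediate
14 | (2R,3S)-1,3-dimethyl-2-{2-[(4R)-2,2,4-trimethyl-1,3-dioxan-4-yl]ethyl}-6-[(triisopropylsilyl)oxy]bicyclo[4.1.0]heptan-3-ol | CC12CC1(O[Si](C(C)C)(C(C)C)C(C)C)CC[C@](C)(O)[C@@H]2CC[C@@](C)(O3)CCOC3(C)C | intermediate
15 | (2R,3S)-1,3-dimethyl-2-{2-[(4R)-2,2,4-trimethyl-1,3-dioxan-4-yl]ethyl}bicyclo[4.1.0]heptane-3,6-diol (cyclopropanol) | CC12CC1(O)CC[C@](C)(O)[C@@H]2CC[C@@](C)(O3)CCOC3(C)C | intermediate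
16 | (3R,4S)-4-hydroxy-2,2,4-trimethyl-3-{2-[(4R)-2,2,4-trimethyl-1,3-dioxan-4-yl]ethyl}cyclohexan-1-one | CC1(C)C(=O)CC[C@](C)(O)[C@@H]1CC[C@@](C)(O2)CCOC2(C)C | intermediate
17 | (3R,4S)-3-[(3R)-3,5-dihydroxy-3-methylpentyl]-4-hydroxy-2,2,4-trimethylcyclohexan-1-one | CC1(C)C(=O)CC[C@](C)(O)[C@@H]1CC[C@@](C)(O)CCO | intermediate
18 | umbelliferone, 7-hydroxy-2H-chromen-2-one | Oc1ccc2ccc(=O)oc2c1 | starting material
19 | 7-({(3R)-3-hydroxy-5-[(1R,2S)-2-hydroxy-2,6,6-trimethyl-5-oxocyclohexyl]-3-methylpentyl}oxy)-2H-chromen-2-one | CC1(C)C(=O)CC[C@](C)(O)[C@@H]1CC[C@@](C)(O)CCOc1ccc2ccc(=O)oc2c1 | target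

**Step count and risks**

Total: 11 steps. Longest linear sequence: 11 steps (1 → 19).

Steps most likely to fail:

Step 6. The hindered, trisubstituted diene terminus may react slowly with the only moderately reactive methacrolein, so that protodesilylation of the diene by the strongly acidic catalyst competes and the endo and enantiofacial preferences erode. The fallback sets out from 9 and changes the dienophile and the way the carbinol is made. Cycloaddition of 9 with the far more reactive 2-bromoprop-2-enal under the same catalyst class should give the bromo aldehyde F1 (formyl endo, cis to the side chain). Reduction with NaBH4 gives the bromohydrin F2, and K2CO3 in MeOH closes it with inversion at the quaternary carbon to the spiro-epoxide F3, whose oxygen then lies cis to the side chain. LiEt3BH opens the epoxide at its CH2 carbon to the tertiary alcohol F4, which already carries the methyl and hydroxyl groups in the target arrangement. Hydroxyl-assisted Simmons–Smith cyclopropanation of F4 (Et2Zn, CH2I2) comes back to the route at 14, so that steps 7 and 8 are not needed.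

Step 7. Methylene transfer to the tetrasubstituted, hindered enol ether may be slow, leaving time for zinc-halide-induced cleavage of the silyl enol ether or carbonyl side reactions of the free aldehyde. The fallback sets out from 11 and removes the aldehyde for the duration of the cyclopropanation. NaBH4 reduction gives the neopentyl carbinol F5, whose zinc alkoxide should carry the carbenoid to the enol ether (Et2Zn, CH2I2) to give the cyclopropyl carbinol F6. Oxidation with Dess–Martin periodinane comes back to the route at 12.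

Step 8. Hydrogen migration in the Criegee intermediate (over-oxidation to the carboxylic acid) may compete with migration of the tertiary alkyl group. The fallback sets out from 12 and replaces the aldehyde by a methyl ketone, for which only the tertiary group can migrate. MeMgBr addition gives the secondary carbinol F7 (both carbinol epimers), Dess–Martin oxidation gives the methyl ketone F8, and Baeyer–Villiger oxidation (mCPBA, NaHCO3) gives the tertiary acetate F9 with retention. Methanolysis with K2CO3 in MeOH comes back to the route at 14.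

Further compounds
F1 | step 6 | (1R,2R)-1-bromo-3-methyl-2-{2-[(4R)-2,2,4-trimethyl-1,3-dioxan-4-yl]ethyl}-4-[(triisopropylsilyl)oxy]cyclohex-3-ene-1-carbaldehyde | CC1=C(O[Si](C(C)C)(C(C)C)C(C)C)CC[C@](Br)(C=O)[C@@H]1CC[C@@](C)(O2)CCOC2(C)C
F2 | step 6 | [(1R,2R)-1-bromo-3-methyl-2-{2-[(4R)-2,2,4-trimethyl-1,3-dioxan-4-yl]ethyl}-4-[(triisopropylsilyl)oxy]cyclohex-3-en-1-yl]methanol | CC1=C(O[Si](C(C)C)(C(C)C)C(C)C)CC[C@](Br)(CO)[C@@H]1CC[C@@](C)(O2)CCOC2(C)C
F3 | step 6 | (3S,4R)-5-methyl-4-{2-[(4R)-2,2,4-trimethyl-1,3-dioxan-4-yl]ethyl}-6-[(triisopropylsilyl)oxy]-1-oxaspiro[2.5]oct-5-ene | CC1=C(O[Si](C(C)C)(C(C)C)C(C)C)CC[C@@]2(CO2)[C@@H]1CC[C@@](C)(O3)CCOC3(C)C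
F4 | step 6 | (1S,2R)-1,3-dimethyl-2-{2-[(4R)-2,2,4-trimethyl-1,3-dioxan-4-yl]ethyl}-4-[(triisopropylsilyl)oxy]cyclohex-3-en-1-ol | CC1=C(O[Si](C(C)C)(C(C)C)C(C)C)CC[C@](C)(O)[C@@H]1CC[C@@](C)(O2)CCOC2(C)C
F5 | step 7 | [(1S,2S)-1,3-dimethyl-2-{2-[(4R)-2,2,4-trimethyl-1,3-dioxan-4-yl]ethyl}-4-[(triisopropylsilyl)oxy]cyclohex-3-en-1-yl]methanol | CC1=C(O[Si](C(C)C)(C(C)C)C(C)C)CC[C@](C)(CO)[C@@H]1CC[C@@](C)(O2)CCOC2(C)C
F6 | step 7 | [(2S,3S)-1,3-dimethyl-2-{2-[(4R)-2,2,4-trimethyl-1,3-dioxan-4-yl]ethyl}-6-[(triisopropylsilyl)oxy]bicyclo[4.1.0]heptan-3-yl]methanol | CC12CC1(O[Si](C(C)C)(C(C)C)C(C)C)CC[C@](C)(CO)[C@@H]2CC[C@@](C)(O3)CCOC3(C)C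
F7 | step 8 | 1-[(2S,3S)-1,3-dimethyl-2-{2-[(4R)-2,2,4-trimethyl-1,3-dioxan-4-yl]ethyl}-6-[(triisopropylsilyl)oxy]bicyclo[4.1.0]heptan-3-yl]ethan-1-ol | CC12CC1(O[Si](C(C)C)(C(C)C)C(C)C)CC[C@](C)(C(C)O)[C@@H]2CC[C@@](C)(O3)CCOC3(C)C
F8 | step 8 | 1-[(2R,3S)-1,3-dimethyl-2-{2-[(4R)-2,2,4-trimethyl-1,3-dioxan-4-yl]ethyl}-6-[(triisopropylsilyl)oxy]bicyclo[4.1.0]heptan-3-yl]ethan-1-one | CC12CC1(O[Si](C(C)C)(C(C)C)C(C)C)CC[C@](C)(C(C)=O)[C@@H]2CC[C@@](C)(O3)CCOC3(C)C
F9 | step 8 | (2R,3S)-1,3-dimethyl-2-{2-[(4R)-2,2,4-trimethyl-1,3-dioxan-4-yl]ethyl}-6-[(triisopropylsilyl)oxy]bicyclo[4.1.0]heptan-3-yl acetate | CC12CC1(O[Si](C(C)C)(C(C)C)C(C)C)CC[C@](C)(OC(C)=O)[C@@H]2CC[C@@](C)(O3)CCOC3(C)C
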